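Ring A = the dimethoxybenzo ring (C4a–C8a), ring B = the dihydro ring (C1–C4), ring C = the pendant guaiacyl ring; locants follow the target (C1 carries ring C, C2 carries the CH2OH carbon C9', C3 carries the CHO carbon C9, C4 is the benzylic CH). Rings A and C are bought; ring B is the only ring made, and it is closed by the C2–C3 bond.
Target 15 ⇐ 13 ⇐ 9: the enal is unmasked from a dimethyl acetal, C3=C4 comes from syn-dehydration of a C3 carbinol toward the benzylic C4, and CH2OH from an ester.
9 ⇐ 5 + 7 in one operation: enantioselective rhodium-catalysed conjugate addition of ring C to C1 of an achiral cinnamate, whose C2 rhodium enolate then closes ring B by aldol addition to a C3 ketone (C1–aryl bond, C2–C3 bond, ring B and both lasting stereocentres at once).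
Enabling feature: C2 lies α to the exocyclic oxygenated carbon C9' and β to the diaryl-bearing C1, while C3 lies α to C9 and is joined through C4 to the ring A carbon ortho to the one bearing C1; a C1=C2–CO2Me acceptor and a C4H2–C3(=O)–C9H(OMe)2 ketone on adjacent carbons of ring A therefore put the C2 enolate and the C3 carbonyl in position for a six-membered closure, and conjugation of C3=C4 with ring A steers the later dehydration.
5 ⇐ 3 + 4 (palladium-catalysed ketone α-arylation) ⇐ 1 + 2 (Wittig); 7 ⇐ 6 (silylation).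

Key step: step 4

Assumption: (R)-BINAP is written for the ligand antipode that delivers the aryl group to the Re face of C1 of cinnamate 5; if a pilot run shows the opposite sense of induction, (S)-BINAP is used instead.

Step 1
Reactants: 1 2-bromo-4,5-dimethoxybenzaldehyde; 2 methyl 2-(triphenyl-λ5-phosphanylidene)acetate
Product: 3 methyl (E)-3-(2-bromo-4,5-dimethoxyphenyl)prop-2-enoate
Conditions: toluene, 90 °C
Reagents that add atoms: none
Why: Wittig reaction of an ester-stabilised ylide, which should give the (E)-cinnamate and leaves the aryl bromide and the methoxy groups untouched.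

Step 2
Reactants: 3 methyl (E)-3-(2-bromo-4,5-dimethoxyphenyl)prop-2-enoate; 4 1,1-dimethoxypropan-2-one
Product: 5 methyl (E)-3-[2-(3,3-dimethoxy-2-oxopropyl)-4,5-dimethoxyphenyl]prop-2-enoate
Conditions: Pd2(dba)3 (2 mol%), Xantphos (5 mol%), K3PO4 (2 equiv), 4 (3 equiv), toluene, 80 °C
Reagents that add atoms: none
Why: Buchwald–Hartwig-type palladium-catalysed α-arylation of a methyl ketone, in which the aryl-palladium bromide from 3 couples with the unhindered CH3-side enolate of 4 (the acetal-bearing side is hindered) and the weak base K3PO4 spares the methyl ester and the (E)-acrylate.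

Step 3
Reactants: 6 2-methoxy-4-(4,4,5,5-tetramethyl-1,3,2-dioxaborolan-2-yl)phenol
Product: 7 tert-butyl[2-methoxy-4-(4,4,5,5-tetramethyl-1,3,2-dioxaborolan-2-yl)phenoxy]dimethylsilane
Conditions: TBSCl, imidazole, DMF, rt
Reagents that add atoms: tert-butyldimethylsilyl chloride, CC(C)(C)[Si](C)(C)Cl
Why: Imidazole-promoted silylation of the phenol, which leaves the pinacol boronate intact and masks the acidic phenol through steps 4 to 7.

Step 4
Reactants: 5 methyl (E)-3-[2-(3,3-dimethoxy-2-oxopropyl)-4,5-dimethoxyphenyl]prop-2-enoate; 7 tert-butyl[2-methoxy-4-(4,4,5,5-tetramethyl-1,3,2-dioxaborolan-2-yl)phenoxy]dimethylsilane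
Product: 9 methyl (1S,2R,3S)-1-[4-(tert-butyldimethylsilyloxy)-3-methoxyphenyl]-3-(dimethoxymethyl)-3-hydroxy-6,7-dimethoxy-1,2,3,4-tetrahydronaphthalene-2-carboxylate, via rhodium ester enolate 8 (not isolated)
Conditions: [Rh(OH)((R)-binap)]2 (2.5 mol%), 7 (2 equiv), H2O (5 equiv), 1,4-dioxane, 70 °C, no added base
Reagents that add atoms: none
Why: Proposed new method: transmetalation of 7 to the monovalent rhodium hydroxide gives an aryl–rhodium species that adds syn across the (E)-C1=C2 bond of 5 with ring C going to C1, and the resulting oxa-π-allyl rhodium ester enolate 8 adds through C2 to the C3 ketone before water hydrolyses the rhodium aldolate and returns the catalyst; the closest known reaction types are the rhodium-catalysed tandem conjugate arylation–aldol cyclisation of keto-enones with arylboronic acids and the Hayashi–Miyaura 1,4-arylation of cinnamate esters, the new element being capture of an ester-derived rhodium enolate by a pendant ketone. Ring B closes by a 6-(enolexo)-exo-trig aldol addition in which the two ortho carbons of ring A (C8a and C4a) hold C2 and C3 in a chair-like Zimmerman–Traxler array. C1 is set by the chiral ligand (aryl delivery to the Re face of C1), C2 by 1,3-allylic strain in the enolate (C1–H eclipses the enolate plane, so the ketone tethered through ring A attacks anti to ring C, giving the 1,2-trans relationship that is also the more stable one), and C3 by the rhodium-bridged chair (hydroxyl cis to the ester), this last centre being removed in step 7. The step needs conjugate addition to outrun 1,2-arylation of the ketone, and needs the enolate to form only at C2 although the benzylic C4–H2 is the more acidic site: the first rests on the known preference of aryl–rhodium species for enoates over ketones, the second on making the enolate by carbometalation under base-free conditions, and the α-keto acetal carbonyl is electrophilic enough for the aldol to compete with protonation.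

Step 5
Reactants: 9 methyl (1S,2R,3S)-1-[4-(tert-butyldimethylsilyloxy)-3-methoxyphenyl]-3-(dimethoxymethyl)-3-hydroxy-6,7-dimethoxy-1,2,3,4-tetrahydronaphthalene-2-carboxylate
Product: 10 (1S,2S,3S)-1-[4-(tert-butyldimethylsilyloxy)-3-methoxyphenyl]-3-(dimethoxymethyl)-2-(hydroxymethyl)-6,7-dimethoxy-1,2,3,4-tetrahydronaphthalen-3-ol (target locants)
Conditions: LiBH4 (3 equiv), THF, 0 °C to rt
Reagents that add atoms: none
Why: Hydroxyl-assisted reduction of the β-hydroxy ester to the primary alcohol by LiBH4, which spares the dimethyl acetal and the aryl silyl ether and does not enolise C2 (the C2 descriptor changes only because the CIP priorities change).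

Step 6
Reactants: 10 (1S,2S,3S)-1-[4-(tert-butyldimethylsilyloxy)-3-methoxyphenyl]-3-(dimethoxymethyl)-2-(hydroxymethyl)-6,7-dimethoxy-1,2,3,4-tetrahydronaphthalen-3-ol
Product: 11 (1S,2S,3S)-2-[(tert-butyldimethylsilyloxy)methyl]-1-[4-(tert-butyldimethylsilyloxy)-3-methoxyphenyl]-3-(dimethoxymethyl)-6,7-dimethoxy-1,2,3,4-tetrahydronaphthalen-3-ol (target locants)
Conditions: TBSCl (1.2 equiv), imidazole, DMF, 0 °C
Reagents that add atoms: tert-butyldimethylsilyl chloride, CC(C)(C)[Si](C)(C)Cl
Why: Selective silylation of the primary alcohol (the tertiary C3 carbinol is too hindered for TBSCl/imidazole), which keeps the primary hydroxyl away from the dehydrating reagent of step 7.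

Step 7
Reactants: 11 (1S,2S,3S)-2-[(tert-butyldimethylsilyloxy)methyl]-1-[4-(tert-butyldimethylsilyloxy)-3-methoxyphenyl]-3-(dimethoxymethyl)-6,7-dimethoxy-1,2,3,4-tetrahydronaphthalen-3-ol
Product: 13 tert-butyl{[(1S,2R)-1-[4-(tert-butyldimethylsilyloxy)-3-methoxyphenyl]-3-(dimethoxymethyl)-6,7-dimethoxy-1,2-dihydronaphthalen-2-yl]methoxy}dimethylsilane, via tertiary sulfamate ester 12 (not isolated)
Conditions: methyl N-(triethylammoniosulfonyl)carbamate (Burgess reagent, 3 equiv), toluene, 60 °C
Reagents that add atoms: none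
Why: Burgess dehydration, in which the tertiary alcohol forms sulfamate 12 and this undergoes thermal syn elimination; the only syn β-hydrogens are the benzylic C4–H2 (H2 is trans to the C3 oxygen and no longer acidic), so the C3=C4 bond conjugated with ring A should form while C1 and C2 stay in place.

Step 8
Reactants: 13 tert-butyl{[(1S,2R)-1-[4-(tert-butyldimethylsilyloxy)-3-methoxyphenyl]-3-(dimethoxymethyl)-6,7-dimethoxy-1,2-dihydronaphthalen-2-yl]methoxy}dimethylsilane
Product: 15 (1S,2R)-1-(4-hydroxy-3-methoxyphenyl)-2-(hydroxymethyl)-6,7-dimethoxy-1,2-dihydronaphthalene-3-carbaldehyde, via desilylated acetal 14 (not isolated)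
Conditions: TBAF (2.5 equiv), THF, 0 °C; then 1 M aq. HCl, rt
Reagents that add atoms: water, O
Why: Fluoride cleaves both silyl ethers while the base-sensitive enal is still masked as its acetal, and brief dilute acid then hydrolyses the allylic dimethyl acetal through its conjugated oxocarbenium ion to the enal, neither stage touching C1 or C2.

Compound list
1 | 2-bromo-4,5-dimethoxybenzaldehyde | O=Cc1cc(OC)c(OC)cc1Br | starting material
2 | methyl 2-(triphenyl-λ5-phosphanylidene)acetate | COC(=O)C=P(c1ccccc1)(c1ccccc1)c1ccccc1 | starting material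
3 | methyl (E)-3-(2-bromo-4,5-dimethoxyphenyl)prop-2-enoate | COC(=O)/C=C/c1cc(OC)c(OC)cc1Br | intermediate
4 | 1,1-dimethoxypropan-2-one | CC(=O)C(OC)OC | starting material
5 | methyl (E)-3-[2-(3,3-dimethoxy-2-oxopropyl)-4,5-dimethoxyphenyl]prop-2-enoate | COC(=O)/C=C/c1cc(OC)c(OC)cc1CC(=O)C(OC)OC | intermediate
6 | 2-methoxy-4-(4,4,5,5-tetramethyl-1,3,2-dioxaborolan-2-yl)phenol | COc1cc(B2OC(C)(C)C(C)(C)O2)ccc1O | starting material
7 | tert-butyl[2-methoxy-4-(4,4,5,5-tetramethyl-1,3,2-dioxaborolan-2-yl)phenoxy]dimethylsilane | COc1cc(B2OC(C)(C)C(C)(C)O2)ccc1O[Si](C)(C)C(C)(C)C | intermediate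
8 | O-bound rhodium enolate of methyl (3S)-3-[4-(tert-butyldimethylsilyloxy)-3-methoxyphenyl]-3-[2-(3,3-dimethoxy-2-oxopropyl)-4,5-dimethoxyphenyl]propanoate (BINAP on rhodium not drawn; not isolated) | COc1cc([C@H](/C=C(/OC)O[Rh])c2cc(OC)c(OC)cc2CC(=O)C(OC)OC)ccc1O[Si](C)(C)C(C)(C)C | intermediate
9 | methyl (1S,2R,3S)-1-[4-(tert-butyldimethylsilyloxy)-3-methoxyphenyl]-3-(dimethoxymethyl)-3-hydroxy-6,7-dimethoxy-1,2,3,4-tetrahydronaphthalene-2-carboxylate | COc1cc([C@H]2c3cc(OC)c(OC)cc3C[C@@](O)(C(OC)OC)[C@@H]2C(=O)OC)ccc1O[Si](C)(C)C(C)(C)C | intermediate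
10 | (1S,2S,3S)-1-[4-(tert-butyldimethylsilyloxy)-3-methoxyphenyl]-3-(dimethoxymethyl)-2-(hydroxymethyl)-6,7-dimethoxy-1,2,3,4-tetrahydronaphthalen-3-ol (target locants) | COc1cc([C@H]2c3cc(OC)c(OC)cc3C[C@@](O)(C(OC)OC)[C@@H]2CO)ccc1O[Si](C)(C)C(C)(C)C | intermediate
11 | (1S,2S,3S)-2-[(tert-butyldimethylsilyloxy)methyl]-1-[4-(tert-butyldimethylsilyloxy)-3-methoxyphenyl]-3-(dimethoxymethyl)-6,7-dimethoxy-1,2,3,4-tetrahydronaphthalen-3-ol (target locants) | COc1cc([C@H]2c3cc(OC)c(OC)cc3C[C@@](O)(C(OC)OC)[C@@H]2CO[Si](C)(C)C(C)(C)C)ccc1O[Si](C)(C)C(C)(C)C | intermediate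
12 | triethylammonium salt of the C3 O-sulfonyl-N-(methoxycarbonyl)amide (sulfamate ester) of 11 (not isolated) | COc1cc([C@H]2c3cc(OC)c(OC)cc3C[C@@](OS(=O)(=O)[N-]C(=O)OC)(C(OC)OC)[C@@H]2CO[Si](C)(C)C(C)(C)C)ccc1O[Si](C)(C)C(C)(C)C.CC[NH+](CC)CC | intermediate
13 | tert-butyl{[(1S,2R)-1-[4-(tert-butyldimethylsilyloxy)-3-methoxyphenyl]-3-(dimethoxymethyl)-6,7-dimethoxy-1,2-dihydronaphthalen-2-yl]methoxy}dimethylsilane | COc1cc([C@H]2c3cc(OC)c(OC)cc3C=C(C(OC)OC)[C@@H]2CO[Si](C)(C)C(C)(C)C)ccc1O[Si](C)(C)C(C)(C)C | intermediate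
14 | [(1S,2R)-3-(dimethoxymethyl)-1-(4-hydroxy-3-methoxyphenyl)-6,7-dimethoxy-1,2-dihydronaphthalen-2-yl]methanol (not isolated) | COc1cc([C@H]2c3cc(OC)c(OC)cc3C=C(C(OC)OC)[C@@H]2CO)ccc1O | intermediate
15 | (1S,2R)-1-(4-hydroxy-3-methoxyphenyl)-2-(hydroxymethyl)-6,7-dimethoxy-1,2-dihydronaphthalene-3-carbaldehyde, systematic name (3R,4S)-4-(4-hydroxy-3-methoxyphenyl)-3-(hydroxymethyl)-6,7-dimethoxy-3,4-dihydronaphthalene-2-carbaldehyde | COc1cc([C@H]2c3cc(OC)c(OC)cc3C=C(C=O)[C@@H]2CO)ccc1O | target

Total step count: 8. Longest linear sequence: 7 (steps 1, 2, 4, 5, 6, 7, 8; step 3 is a one-step side branch).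

Steps most likely to fail

Step 4 (proposed new method). The rhodium ester enolate may be quenched before ring closure, either by water or by proton transfer from the acidic benzylic C4 methylene, or the aryl group may add to the activated ketone. The fallback uses known chemistry and sets out from 5 and 7. Oxidative Mizoroki–Heck arylation of the cinnamate with the boronate (Pd(OAc)2, 2,9-dimethyl-1,10-phenanthroline, O2, DMF, 50 °C) proceeds by syn-insertion and syn-β-hydride elimination, which place ring C trans to the ester. It should give methyl (Z)-3-[4-(tert-butyldimethylsilyloxy)-3-methoxyphenyl]-3-[2-(3,3-dimethoxy-2-oxopropyl)-4,5-dimethoxyphenyl]prop-2-enoate F1. An enantioselective copper hydride reductive aldol cyclisation of the keto-enoate follows (Cu(OAc)2, DTBM-SEGPHOS in the antipode that delivers hydride to the face giving 1S, (EtO)2MeSiH, toluene, 0 °C, then NH4F in methanol). Hydride goes to C1 and the copper enolate at C2 closes ring B onto the C3 ketone under aprotic conditions. The route is rejoined at 9.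

Step 2. The product enol may cyclise by conjugate addition of its oxygen onto the ortho-acrylate under the basic conditions, and the new, more acidic benzylic position may be arylated a second time. The fallback sets out from 4 and builds the ketone arm before any acrylate is present. Palladium-catalysed α-arylation of 4 with an excess of commercial, symmetric 1,2-dibromo-4,5-dimethoxybenzene (same Pd2(dba)3/Xantphos/K3PO4 system) should give 1-(2-bromo-4,5-dimethoxyphenyl)-3,3-dimethoxypropan-2-one F2. A Mizoroki–Heck reaction with methyl acrylate under amine base (Pd(OAc)2, P(o-tol)3, Et3N, DMF, 100 °C) then installs the (E)-acrylate. The route is rejoined at 5.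

Step 7. The hindered tertiary carbinol may fail to form the sulfamate, or elimination may take place toward C2 instead of C4. The fallback sets out from 11 and replaces the dehydration by a base-mediated epoxide-to-allylic-alcohol isomerisation, whose regiochemistry is fixed by the syn, benzylic C4 hydrogen.
- Acetal hydrolysis under silyl-ether-compatible conditions (LiBF4, wet acetonitrile, 60 °C) should give (1S,2S,3S)-2-[(tert-butyldimethylsilyloxy)methyl]-1-[4-(tert-butyldimethylsilyloxy)-3-methoxyphenyl]-3-hydroxy-6,7-dimethoxy-1,2,3,4-tetrahydronaphthalene-3-carbaldehyde F3.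
- NaBH4 in methanol at 0 °C reduces it to the corresponding 3-(hydroxymethyl)-3-ol, diol F4.
- NaH and N-tosylimidazole in THF close the spiro-epoxide F5 (the primary oxygen leaves as tosylate and the C3 oxygen is retained).
- Diethylaluminium 2,2,6,6-tetramethylpiperidide in toluene at 0 °C removes the C4 hydrogen syn to the epoxide oxygen (H2 is anti and unavailable) and should give the allylic alcohol [(1S,2R)-2-[(tert-butyldimethylsilyloxy)methyl]-1-[4-(tert-butyldimethylsilyloxy)-3-methoxyphenyl]-6,7-dimethoxy-1,2-dihydronaphthalen-3-yl]methanol F6.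
- MnO2 in CH2Cl2 oxidises the allylic alcohol to the bis-silylated enal F7.
- TBAF in THF at 0 °C removes both silyl groups, and the route is rejoined at 15.

Further compounds
F1 | step 4 | methyl (Z)-3-[4-(tert-butyldimethylsilyloxy)-3-methoxyphenyl]-3-[2-(3,3-dimethoxy-2-oxopropyl)-4,5-dimethoxyphenyl]prop-2-enoate | COC(=O)/C=C(/c1ccc(O[Si](C)(C)C(C)(C)C)c(OC)c1)c1cc(OC)c(OC)cc1CC(=O)C(OC)OC
F2 | step 2 | 1-(2-bromo-4,5-dimethoxyphenyl)-3,3-dimethoxypropan-2-one | COC(OC)C(=O)Cc1cc(OC)c(OC)cc1Br
F3 | step 7 | (1S,2S,3S)-2-[(tert-butyldimethylsilyloxy)methyl]-1-[4-(tert-butyldimethylsilyloxy)-3-methoxyphenyl]-3-hydroxy-6,7-dimethoxy-1,2,3,4-tetrahydronaphthalene-3-carbaldehyde | COc1cc([C@H]2c3cc(OC)c(OC)cc3C[C@@](O)(C=O)[C@@H]2CO[Si](C)(C)C(C)(C)C)ccc1O[Si](C)(C)C(C)(C)C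
F4 | step 7 | (1S,2S,3S)-2-[(tert-butyldimethylsilyloxy)methyl]-1-[4-(tert-butyldimethylsilyloxy)-3-methoxyphenyl]-3-(hydroxymethyl)-6,7-dimethoxy-1,2,3,4-tetrahydronaphthalen-3-ol | COc1cc([C@H]2c3cc(OC)c(OC)cc3C[C@@](O)(CO)[C@@H]2CO[Si](C)(C)C(C)(C)C)ccc1O[Si](C)(C)C(C)(C)C
F5 | step 7 | spiro-epoxide of F4 (oxirane spiro-fused at C3, C3 oxygen retained, 1S,2S,3S) | COc1cc([C@H]2c3cc(OC)c(OC)cc3C[C@@]4(CO4)[C@@H]2CO[Si](C)(C)C(C)(C)C)ccc1O[Si](C)(C)C(C)(C)C
F6 | step 7 | [(1S,2R)-2-[(tert-butyldimethylsilyloxy)methyl]-1-[4-(tert-butyldimethylsilyloxy)-3-methoxyphenyl]-6,7-dimethoxy-1,2-dihydronaphthalen-3-yl]methanol | COc1cc([C@H]2c3cc(OC)c(OC)cc3C=C(CO)[C@@H]2CO[Si](C)(C)C(C)(C)C)ccc1O[Si](C)(C)C(C)(C)C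
F7 | step 7 | (1S,2R)-2-[(tert-butyldimethylsilyloxy)methyl]-1-[4-(tert-butyldimethylsilyloxy)-3-methoxyphenyl]-6,7-dimethoxy-1,2-dihydronaphthalene-3-carbaldehyde | COc1cc([C@H]2c3cc(OC)c(OC)cc3C=C(C=O)[C@@H]2CO[Si](C)(C)C(C)(C)C)ccc1O[Si](C)(C)C(C)(C)C
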